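## Structural features

The target 12 is an ester. A para-disubstituted benzene ring carries a free phenolic hydroxyl and, opposite to it, a CH2CH2O tether whose oxygen is acylated by an unbranched, saturated dotriacontanoyl chain (C1 carbonyl to C32 methyl). The benzene ring is the only ring, and there is no stereocentre and no double bond outside the arene, so no neighbouring stereocentres have to be related. The ester is the single link between the two halves and is the fragile point toward hydroxide, alkoxide, strong hydride donors and organometallic reagents. The free phenol is acidic, competes for acyl donors and can be oxidised, so it must be masked while carbon–carbon bonds are made. The alkyl C–O bond of the ester is homobenzylic, not benzylic, which allows a hydrogenolytic unmasking of the phenol at the end. The real difficulty is chain-length fidelity and handling: C32 acyl building blocks are scarce, the intermediates are waxes that dissolve poorly below about 40 °C, and homologues differing by one or two CH2 groups cannot realistically be removed, so the carbon count must be fixed by construction. The key step uses the fact that C1 and C2, next to the ester oxygen, form an acetate unit: a cut between C2 and C3 leaves C3 to C32 as a C30 acyl unit with the skeleton of triacontanoic acid, and a two-carbon malonate-derived piece that can already carry the arylethyl ester.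

## Logic of the disconnections

12 ⇒ 11. The phenolic O–H is traded for an O–CH2Ph bond and the C2–C3 single bond for a double bond. Both changes are reversed by one hydrogenation, and the masked phenol cannot compete for acyl donors earlier in the route. The gain is that the only acidic, oxidisable group is silenced throughout at no cost in steps. The forward step must reduce the alkene and cleave the benzylic C–O bond without touching the ester, which is plausible because the ester alkyl C–O bond is homobenzylic.

11 ⇒ 9 (through 10). The C2=C3 π bond is traded for a C3–O bond and a C2–H bond, first as the sulfonate 10 and then as the alcohol 9. Oxygen at C3 is the footprint of an acylation of an acetate unit. There is no gain in size, but the oxidation pattern now points at the C2–C3 bond. The forward elimination needs a non-nucleophilic base that spares the ester; position and geometry of the alkene do not matter.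

9 ⇒ 8. The C3–H and O–H bonds are removed to reach the C3 carbonyl of 8, which is the direct product of a Claisen-type union. The forward step needs a hydride donor that reduces the ketone and not the ester. The stereocentre formed at C3 is temporary and needs no control.

8 ⇒ 6 + 3 (through 7). The C2–C3 bond is cut. This is the only cut that divides the C32 acyl chain into a purchasable length (the C30 acyl group of 6) and a two-carbon unit (in 3) that already holds the ester link and the masked phenol. It is the largest simplification of the route, since each fragment is one operation away from catalogue compounds. The forward step must acylate carbon and not oxygen, only once, and without strong base. The extra carboxyl of 3 provides the chelation for this, and its loss from 7 as CO2 drives the union.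

6 ⇒ 4 + 5. The acyl C–N bond of 6 is cut. 6 is an activated form of 4 that is made under neutral conditions without HCl, and the cut leads back to an acid of defined chain length. The forward step needs complete activation and removal of CO2 before the carbon nucleophile is added.

3 ⇒ 1 + 2. The ester C–O bond between the malonyl carbonyl and the oxygen of 2 is cut, and the acid end is traced back to the cyclic acylal 1. Ring-opening of 1 by 2 gives the half-ester in one operation with the second carboxyl already free, so two ester groups never have to be told apart. Both components are catalogue compounds. The forward step must stay cool enough for the half-acid not to decarboxylate.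

## Other disconnections considered

Alternative 1: The chain is cut in its middle, at C9–C10, after a double bond has been placed there in thought. In the forward direction 2-(4-hydroxyphenyl)ethyl dec-9-enoate A1 and an excess of 1-tetracosene A2 would be joined by cross-metathesis with the second-generation Grubbs catalyst to give 2-(4-hydroxyphenyl)ethyl (E)-dotriacont-9-enoate A3, and hydrogenation of A3 would give 12.
- In its favour: the ruthenium carbene tolerates the free phenol and the ester, so no protecting group is needed. The sequence (acylation to A1, metathesis, hydrogenation) would be about three steps against five, so on step and protecting-group economy this is the better plan.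
- Against it here: A1 and A2 are both unhindered terminal alkenes of the same reactivity class, so only the excess of A2 steers the exchange and self-metathesis of each partner competes. The hydrocarbon formed from A2 alone would be a wax of polarity close to A3.
- More serious for a compound defined by its chain length: ruthenium hydride species from catalyst decay can move a terminal double bond along the chain before the exchange. After hydrogenation this would leave C31 and C33 homologues that cannot be separated from 12. A2 itself would also have to be free of homologues, and A1 calls for selective acylation of the aliphatic hydroxyl next to the free phenol.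
- Comparison: on structure, the cut lies in a featureless part of the chain and uses no handle of the molecule, whereas the chosen cut sits next to the only functional group. On mechanism, a reversible exchange through metallacyclobutanes under statistical control stands against an irreversible, chelate-directed acylation whose carbon count is fixed by 4. Both plans end with the same kind of hydrogenation, so they are equal on that point.

Alternative 2: The cut is again inside the chain, at C11–C12, now as a union of two alkyl radicals. Docosanoic acid A4 in excess and 12-{2-[4-(acetyloxy)phenyl]ethoxy}-12-oxododecanoic acid A5 would be electrolysed together at a platinum anode. Both carboxylates would be decarboxylated and the two primary radicals would combine to 2-[4-(acetyloxy)phenyl]ethyl dotriacontanoate A6, from which mild cleavage of the aryl acetate would give 12.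
- In its favour: the coupling product is already saturated and at the final oxidation level, so only one deprotection follows the key step, against three steps in the chosen plan. That is a clear advantage. The feedstocks are cheap fatty acids of defined length, no metal reagent is consumed, and chain-length fidelity is equal to that of the chosen plan.
- Against it here: the two radicals do not discriminate, so A6 would be accompanied by the symmetrical hydrocarbon from A4 and the symmetrical diester from A5, and the material balance on A5 would be statistical.
- The usual medium, methanol partly neutralised with base, threatens the aryl acetate and the arylethyl ester by methanolysis. A4 dissolves poorly in it, and the oxygenated arene may be oxidised at the high anode potential that the decarboxylation needs.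
- A5 needs a statistical mono-esterification of a diacid and a selective acetylation, so the total count (about four to five steps) would be no shorter.
- Comparison: on structure, both plans fix the carbon count by construction. On mechanism, an unselective radical dimerisation stands against a polar bond formation in which each partner has one defined role.

Alternative 3: The bond between the arene carbon para to oxygen and the adjacent CH2 group is cut. 1-(Benzyloxy)-4-iodobenzene A7 and 2-bromoethyl dotriacontanoate A8 would be coupled reductively with NiI2, 4,4'-di-tert-butyl-2,2'-bipyridine and zinc dust to 2-[4-(benzyloxy)phenyl]ethyl dotriacontanoate A9, and hydrogenolysis of A9 would give 12. Zerovalent nickel should add to A7, the resulting divalent arylnickel iodide should capture the primary alkyl radical generated from A8, and reductive elimination from trivalent nickel should form the bond.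
- In its favour: esters are tolerated, no organometallic reagent has to be prepared, and A9 is one step from 12, so the end game is shorter than in the chosen plan. The benzyl ether plays the same role in both.
- Against it here: the new bond lies inside the arylethanol half, which is purchasable as a unit (compare 2), so the step builds what can be bought. The real problem is untouched, because A8 has to be made from dotriacontanoic acid A10, the scarce C32 component. With A10 in hand, a plain esterification of 2 would reach A9 more directly than any coupling.
- In addition, the alkylnickel or alkylzinc species derived from A8 carries an acyloxy group in the β-position and may lose it by β-elimination. Reduction or dimerisation of either halide competes.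
- Comparison: on structure, the chosen plan creates the C32 chain from a C30 acid, which this alternative presupposes. On mechanism, radical capture at nickel stands against a closed-shell acylation. On step count, this alternative would be the shorter if A10 were freely available.

Key step: step 2

Remark on the chemistry: triacontanoic acid 4 of defined chain length is taken as a purchasable compound, so no oxidation of a C30 alcohol is needed; the acyl chain of 12 is counted as 30 carbons from 4 plus 2 from 3; 9 and 10 are racemic, which has no consequence because C3 ends as a CH2 group.

## Route

Step 1
Reactants: 1 Meldrum's acid (2,2-dimethyl-1,3-dioxane-4,6-dione); 2 2-[4-(benzyloxy)phenyl]ethanol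
Product: 3 3-{2-[4-(benzyloxy)phenyl]ethoxy}-3-oxopropanoic acid
Conditions: toluene, 100 °C, 4 h; extraction into aq. NaHCO3, then acidification with HCl
Reagents that add atoms: none
Why: Thermal ring-opening of Meldrum's acid by a primary alcohol (acyl substitution at the cyclic acylal with loss of acetone) should give the malonic half-ester directly; the freed carboxylic acid does not esterify further under these neutral conditions, and acid–base extraction separates 3 from unreacted 2.

Step 2
Reactants: 4 triacontanoic acid; 5 1,1'-carbonyldiimidazole; 3 3-{2-[4-(benzyloxy)phenyl]ethoxy}-3-oxopropanoic acid
Product: 8 2-[4-(benzyloxy)phenyl]ethyl 3-oxodotriacontanoate, via N-triacontanoylimidazole 6 (not isolated), via 2-triacontanoylmalonic half-ester 7 (not isolated)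
Conditions: 4, 5 (1.05 equiv), THF, 50 °C, 2 h, N2 sweep; then cannulated into 3 (2 equiv), MgCl2 (2 equiv), Et3N (4.5 equiv), THF–MeCN, 45 °C, 16 h; 1 M HCl, then aq. NaHCO3 wash
Reagents that add atoms: none
Why: This is a Masamune–Brooks-type decarboxylative Claisen condensation, the closest known reaction type being the acylation of magnesium malonate half-esters by acyl imidazolides. Acid 4 and 5 first give a mixed carbonic anhydride, which collapses to the acyl imidazolide 6 with loss of CO2 and imidazole. MgCl2 and Et3N convert 3 into a six-membered bidentate magnesium chelate of the malonate enolate-carboxylate, without any strong base. The central carbon of this chelate attacks the acyl carbon of 6 and expels imidazole, which creates the C2–C3 bond and gives the acylmalonate 7 as its magnesium chelate. Loss of CO2 from 7, at the latest on the acidic work-up, gives 8 and makes the condensation irreversible. No ring is closed and no stereocentre is created. The step needs C- over O-acylation, a single acylation and survival of the arylethyl ester: the chelate ties both oxygens to magnesium so that only carbon is free to react, the chelate of 7 is a stabilised tricarbonyl anion that should not take a second acyl group, and Et3N is too weak and too hindered to cleave the ester. A two-fold excess of 3 should consume all of the valuable 6 and is washed out afterwards with aqueous NaHCO3.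

Step 3
Reactants: 8 2-[4-(benzyloxy)phenyl]ethyl 3-oxodotriacontanoate
Product: 9 2-[4-(benzyloxy)phenyl]ethyl 3-hydroxydotriacontanoate (racemic)
Conditions: NaBH4 (1 equiv), THF–EtOH 4:1, −10 → 0 °C; sat. aq. NH4Cl
Reagents that add atoms: none
Why: Borohydride reduces the ketone of a 3-oxo ester much faster than the ester, so low temperature and a limited charge of NaBH4 should stop at the 3-hydroxy ester; the new stereocentre at C3 is formed without control as a racemate, which is intended because C3 becomes a CH2 group two steps later.

Step 4
Reactants: 9 2-[4-(benzyloxy)phenyl]ethyl 3-hydroxydotriacontanoate
Product: 11 2-[4-(benzyloxy)phenyl]ethyl (E)-dotriacont-2-enoate, via 3-mesyloxy ester 10 (not isolated)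
Conditions: MsCl (1.3 equiv), Et3N (1.5 equiv), CH2Cl2, 0 °C, 1 h; then DBU (2.5 equiv), 0 °C → rt
Reagents that add atoms: methanesulfonyl chloride, CS(=O)(=O)Cl (its atoms are present in 10 only and leave again as methanesulfonate)
Why: O-Sulfonylation of the secondary alcohol followed by DBU-induced E1cB elimination of the 3-mesyloxy ester should give the conjugated enoate, mainly as the more stable (E)-isomer; any (Z)- or 3,4-unsaturated isomer is harmless because all converge in step 5, and the stereocentre at C3 disappears.

Step 5
Reactants: 11 2-[4-(benzyloxy)phenyl]ethyl (E)-dotriacont-2-enoate
Product: 12 Basalethanolide A, 2-(4-hydroxyphenyl)ethyl dotriacontanoate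
Conditions: H2 (1 atm), 10% Pd/C, THF–EtOAc 1:1, 40 °C
Reagents that add atoms: none
Why: Heterogeneous catalytic hydrogenation should saturate the conjugated C2=C3 bond and cleave the benzylic C–O bond of the aryl benzyl ether in one operation (hydrogenolysis), whereas the ester, whose alkyl C–O bond is homobenzylic, is not activated toward Pd/C; the warm solvent mixture keeps the waxy substrate and product in solution.

## Compound list

1 | Meldrum's acid (2,2-dimethyl-1,3-dioxane-4,6-dione) | CC1(C)OC(=O)CC(=O)O1 | starting material
2 | 2-[4-(benzyloxy)phenyl]ethanol | OCCc1ccc(OCc2ccccc2)cc1 | starting material
3 | 3-{2-[4-(benzyloxy)phenyl]ethoxy}-3-oxopropanoic acid | OC(=O)CC(=O)OCCc1ccc(OCc2ccccc2)cc1 | intermediate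
4 | triacontanoic acid | CCCCCCCCCCCCCCCCCCCCCCCCCCCCCC(=O)O | starting material
5 | 1,1'-carbonyldiimidazole | O=C(n1ccnc1)n1ccnc1 | starting material
6 | N-triacontanoylimidazole, 1-(1H-imidazol-1-yl)triacontan-1-one | CCCCCCCCCCCCCCCCCCCCCCCCCCCCCC(=O)n1ccnc1 | intermediate (not isolated)
7 | 2-({2-[4-(benzyloxy)phenyl]ethoxy}carbonyl)-3-oxodotriacontanoic acid (2-triacontanoylmalonic half-ester, present as its magnesium chelate; C2 configurationally labile) | CCCCCCCCCCCCCCCCCCCCCCCCCCCCCC(=O)C(C(=O)O)C(=O)OCCc1ccc(OCc2ccccc2)cc1 | intermediate (not isolated)
8 | 2-[4-(benzyloxy)phenyl]ethyl 3-oxodotriacontanoate | CCCCCCCCCCCCCCCCCCCCCCCCCCCCCC(=O)CC(=O)OCCc1ccc(OCc2ccccc2)cc1 | intermediate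
9 | 2-[4-(benzyloxy)phenyl]ethyl 3-hydroxydotriacontanoate (racemic at C3) | CCCCCCCCCCCCCCCCCCCCCCCCCCCCCC(O)CC(=O)OCCc1ccc(OCc2ccccc2)cc1 | intermediate
10 | 2-[4-(benzyloxy)phenyl]ethyl 3-[(methylsulfonyl)oxy]dotriacontanoate (racemic at C3) | CCCCCCCCCCCCCCCCCCCCCCCCCCCCCC(OS(C)(=O)=O)CC(=O)OCCc1ccc(OCc2ccccc2)cc1 | intermediate (not isolated)
11 | 2-[4-(benzyloxy)phenyl]ethyl (E)-dotriacont-2-enoate | CCCCCCCCCCCCCCCCCCCCCCCCCCCCC/C=C/C(=O)OCCc1ccc(OCc2ccccc2)cc1 | intermediate
12 | Basalethanolide A, 2-(4-hydroxyphenyl)ethyl dotriacontanoate | CCCCCCCCCCCCCCCCCCCCCCCCCCCCCCCC(=O)OCCc1ccc(O)cc1 | target

## Step count and least certain steps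

Total step count: 5. Longest linear sequence: 5 steps (1 and 2 → 3 → 8 → 9 → 11 → 12); 4 and 5 enter in step 2, where 6 is made and consumed in the same operation.

Step 2 (key step). What may go wrong: slow or incomplete C-acylation. The C30 acyl imidazolide is only a moderate electrophile and tends to separate from the polar THF–MeCN medium, which leaves time for hydrolysis back to the acid and for acyl transfer to carboxylate oxygen instead of carbon. The fallback sets out from 4 and comes back at 8; it makes the same C2–C3 bond on Meldrum's acid instead of on the half-ester and does not need 3. 4 and 1 would be condensed with DCC and DMAP in CH2Cl2–THF to 5-(1-hydroxytriacontylidene)-2,2-dimethyl-1,3-dioxane-4,6-dione F1, the enol form of the C-acyl Meldrum's acid. Heating F1 with 2 in toluene at about 100 °C should release the acylketene, which 2 traps, and loss of acetone and CO2 should give 8. This is known acyl Meldrum's acid alcoholysis.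

Step 3. What may go wrong: over-reduction of the ester, because the alkoxyborate formed at C3 can deliver hydride to the neighbouring ester carbonyl, and exchange of the arylethyl ester with ethanol under the basic conditions. The fallback sets out from 8 and comes back at 11; it removes the C3 oxygen as a leaving group at the enol stage, so steps 3 and 4 are both bypassed. Tf2O, LiOTf and Et3N in CH2Cl2 at 0 °C should give, through the lithium chelate, 2-[4-(benzyloxy)phenyl]ethyl (Z)-3-{[(trifluoromethyl)sulfonyl]oxy}dotriacont-2-enoate F2. Reduction of F2 with HCO2H and Bu3N under Pd(OAc)2 and PPh3 (zerovalent palladium formed in the flask) in DMF–THF at 60 °C should replace the triflate by hydrogen with retention of the alkene geometry and give 11.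

Step 4. What may go wrong: incomplete elimination when the waxy sulfonate separates from solution, displacement of the sulfonate by chloride, or cleavage of the ester during long exposure to DBU. The fallback sets out from 9 and comes back at 12; it uses radical deoxygenation (Barton–McCombie) instead of elimination. 9 with 1,1'-thiocarbonyldiimidazole and catalytic DMAP in THF at 60 °C should give 2-[4-(benzyloxy)phenyl]ethyl 3-[(1H-imidazol-1-ylcarbonothioyl)oxy]dotriacontanoate F3. (Me3Si)3SiH and AIBN in toluene at 85 °C should then cleave the C3–O bond through the secondary alkyl radical and give 2-[4-(benzyloxy)phenyl]ethyl dotriacontanoate F4. Hydrogenolysis of F4 under the conditions of step 5 gives 12.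

Step 1. What may go wrong: thermal decarboxylation of the malonic half-acid and a second esterification if heating is prolonged. The fallback sets out from 2 and comes back at 3; it is a carbodiimide mono-esterification without heating. 2 would be added to an excess of malonic acid and DCC in MeCN at 0 °C → rt. Filtration of the urea and acid–base extraction should give 3. No new compound arises on this way (F0).

## Further compounds

F1 | step 2 | 5-(1-hydroxytriacontylidene)-2,2-dimethyl-1,3-dioxane-4,6-dione | CCCCCCCCCCCCCCCCCCCCCCCCCCCCCC(O)=C1C(=O)OC(C)(C)OC1=O
F2 | step 3 | 2-[4-(benzyloxy)phenyl]ethyl (Z)-3-{[(trifluoromethyl)sulfonyl]oxy}dotriacont-2-enoate | CCCCCCCCCCCCCCCCCCCCCCCCCCCCC/C(OS(=O)(=O)C(F)(F)F)=C/C(=O)OCCc1ccc(OCc2ccccc2)cc1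
F3 | step 4 | 2-[4-(benzyloxy)phenyl]ethyl 3-[(1H-imidazol-1-ylcarbonothioyl)oxy]dotriacontanoate (racemic at C3) | CCCCCCCCCCCCCCCCCCCCCCCCCCCCCC(OC(=S)n1ccnc1)CC(=O)OCCc1ccc(OCc2ccccc2)cc1
F4 | step 4 | 2-[4-(benzyloxy)phenyl]ethyl dotriacontanoate | CCCCCCCCCCCCCCCCCCCCCCCCCCCCCCCC(=O)OCCc1ccc(OCc2ccccc2)cc1
F0 | step 1 | none | none
A1 | alternative 1 | 2-(4-hydroxyphenyl)ethyl dec-9-enoate | C=CCCCCCCCC(=O)OCCc1ccc(O)cc1
A2 | alternative 1 | 1-tetracosene | CCCCCCCCCCCCCCCCCCCCCCC=C
A3 | alternative 1 | 2-(4-hydroxyphenyl)ethyl (E)-dotriacont-9-enoate | CCCCCCCCCCCCCCCCCCCCCC/C=C/CCCCCCCC(=O)OCCc1ccc(O)cc1
A4 | alternative 2 | docosanoic acid | CCCCCCCCCCCCCCCCCCCCCC(=O)O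
A5 | alternative 2 | 12-{2-[4-(acetyloxy)phenyl]ethoxy}-12-oxododecanoic acid | OC(=O)CCCCCCCCCCC(=O)OCCc1ccc(OC(C)=O)cc1
A6 | alternative 2 | 2-[4-(acetyloxy)phenyl]ethyl dotriacontanoate | CCCCCCCCCCCCCCCCCCCCCCCCCCCCCCCC(=O)OCCc1ccc(OC(C)=O)cc1
A7 | alternative 3 | 1-(benzyloxy)-4-iodobenzene | Ic1ccc(OCc2ccccc2)cc1
A8 | alternative 3 | 2-bromoethyl dotriacontanoate | CCCCCCCCCCCCCCCCCCCCCCCCCCCCCCCC(=O)OCCBr
A9 | alternative 3 | 2-[4-(benzyloxy)phenyl]ethyl dotriacontanoate | CCCCCCCCCCCCCCCCCCCCCCCCCCCCCCCC(=O)OCCc1ccc(OCc2ccccc2)cc1
A10 | alternative 3 | dotriacontanoic acid | CCCCCCCCCCCCCCCCCCCCCCCCCCCCCCCC(=O)O
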